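All runs come from a simulation from invented constants, noise included.

Amounts first: against its charge of starting complex, each flask here takes protic impurity at 2.00% and a varied amount of incoming ligand, counted below in equivalents.

the same everywhere: starting complex 0.82 M; protic impurity 0.0164 M

| run | incoming ligand | remark | time |
|---|---|---|---|
| north-west | 0.93 M | run made earlier |  |
| west | 1.5 M | run made earlier |  |
| south-east | 1.9 M | run made earlier |  |
| elm | 1.64 M |  | 40 min |
| alder | 0.984 M |  | 40 min |
| maple | 2.46 M |  | 40 min |

- north-west (time / min: complex with two exchanged / %): 4.00: 9.2; 8.00: 11.1; 12.0: 10.5; 15.0: 7.6; 20.0: 6.6
- west (time / min: complex with two exchanged / %): 4.00: 15.8; 8.00: 15.3; 12.0: 13.0; 15.0: 9.8; 20.0: 8.4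
- south-east (time / min: complex with two exchanged / %): 4.00: 19.7; 8.00: 18.0; 12.0: 12.6; 15.0: 10.8; 20.0: 6.9

(scatter of a reading: 0.5 percentage points)

* which of these holds the largest part of the starting complex at the end of elm (complex with four exchanged / starting complex / complex with one exchanged / complex with two exchanged / complex with three exchanged)
* which of these holds the largest part of the starting complex at the end of alder (complex with four exchanged / starting complex / complex with one exchanged / complex with two exchanged / complex with three exchanged)
* which of these holds the largest part of the starting complex at the end of maple (complex with four exchanged / starting complex / complex with one exchanged / complex with two exchanged / complex with three exchanged)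
* how much complex with two exchanged is there at the end of maple, in percent of the starting complex charged



Two sets of readings of complex with two exchanged seem not to go together. From the north-west run to the south-east run the ligand rises from 1.13 to 2.32 equivalents, and the reading at 4.00 min becomes twice as large, yet at 20.0 min it stands at 6.6% against 6.9%.

The apparent order in ligand differs along the runs. At 4.00 min, the reading per equivalent stands at 8.11% in the north-west run and 8.50% in the south-east run, which reads as first order in ligand. From 12.0 min to 20.0 min the north-west, west and south-east readings fall with constants of 0.0580 min⁻¹, 0.0546 min⁻¹ and 0.0753 min⁻¹. A ligand charge twice as large thus moves the constant by a factor of 1.30, so the fall reads as pseudo-first-order in the complex itself. The mean, 0.0626 min⁻¹, gives 11.1 min: this is the tail half-life, the time in which the falling reading halves. The reckoning here takes the south-east reading at 20.0 min as a stand-in for maple, that run lying nearest to maple in ligand, and carries it through the remaining 20.0 min at that half-life to an estimate near 1.97% at the end of maple.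

The forecast named starting complex for elm, starting complex for alder and complex with four exchanged for maple, with 3% of complex with two exchanged in maple, between 1% and 6.5%, reading that species as “a low steady-state intermediate”.

Among the asked forms, elm ends with starting complex ahead at 22.8%, alder with starting complex at 45.0%, and maple with complex with four exchanged at 23.3%. Complex with two exchanged in maple stands at 2.77%, against the reckoned 1.97%.

    starting complex + incoming ligand ⇌ leaving ligand + complex with one exchanged (K = 0.310, k = 0.00270 L mol⁻¹ s⁻¹)
    complex with one exchanged + incoming ligand ⇌ leaving ligand + complex with two exchanged (K = 15.0, k = 0.00540 L mol⁻¹ s⁻¹)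
    complex with two exchanged + incoming ligand ⇌ leaving ligand + complex with three exchanged (K = 1.70, k = 0.00170 L mol⁻¹ s⁻¹)
    complex with three exchanged + incoming ligand ⇌ leaving ligand + complex with four exchanged (K = 27.0, k = 0.00120 L mol⁻¹ s⁻¹)
    protic impurity + starting complex → quenched substrate (k = 0.170 L mol⁻¹ s⁻¹)
    leaving ligand → by-product carried off (k = 0.00110 s⁻¹)
    complex with two exchanged → over-reaction product (k = 0.00250 s⁻¹)

At the end of maple, complex with two exchanged goes to over-reaction product with a first-order constant of 0.150 min⁻¹, more than the 0.0565 min⁻¹ of the forward step alone to complex with three exchanged with the remaining ligand. Against the tail half-life of 11.1 min, complex with two exchanged in maple falls from 10.7% at 15 min to 2.77% at 40 min, on average a half-life of 12.8 min. A flask like maple but with 1.20 equivalents of ligand lies beside the north-west run, whose reading at 20.0 min, carried by the tail half-life to 40 min, gives an estimate of 1.89% of complex with two exchanged; that flask gives 2.34%.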